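**Retrosynthetic overview**

1. Feature relied on: ring B is a resorcinol bound through C1' to C2 of the furan ring, with OH at C2' and C4', H at C3' and C6' and prenyl at C5'. A prenyl-terminated 1-methoxy-1,3-bis(silyloxy)diene lays exactly this array onto an ethynyl group on C2.
2. Last disconnection: C1'–C2' and C5'–C6' (Diels–Alder, then loss of methanol) gives 2-ethynyl-7-prenyl-6-silyloxybenzofuran-3-carbaldehyde and the triene made from methyl acetoacetate dianion and prenyl bromide.
3. The alkyne comes from Sonogashira coupling on the 2-chloro-3-formylbenzofuran, that from Vilsmeier chloroformylation of the 7-prenylbenzofuran-2(3H)-one, that from lactonization of 2,4-dihydroxy-3-prenylphenylacetic acid. The acid comes from α-arylation of tert-butyl acetate with an aryl chloride whose prenyl group is placed between the two oxygens by directed ortho-metalation of 4-chlororesorcinol bis-MOM ether.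
4. Ring order: ring A is bought; the furan ring is closed as a lactone (step 6) and aromatised (step 8); ring B is formed last (step 14).

Key step: step 14

Remark on the chemistry: O6 is carried as a triisopropylsilyl ether, which should survive the methanolic carbonate of step 10 better than a tert-butyldimethylsilyl ether. The diene is assumed to form mainly as the 3Z isomer (side chain outward in the s-cis form); the ketene acetal geometry is immaterial. Numbering: benzofuran O1–C7a, ring B C1'–C6'.

**Route**

Step 1
Reactants: 1 4-chlororesorcinol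
Product: 2 1-chloro-2,4-bis(methoxymethoxy)benzene
Conditions: MOMCl, i-Pr2NEt, CH2Cl2, 0 °C → rt
Reagents that add atoms: chloromethyl methyl ether (MOMCl), COCCl
Why: O-alkylation of both phenols (Williamson-type acetal ether formation) gives two MOM ethers that protect the oxygens and act as directing groups for the next step.

Step 2
Reactants: 2 1-chloro-2,4-bis(methoxymethoxy)benzene; 3 prenyl bromide
Product: 5 1-chloro-2,4-bis(methoxymethoxy)-3-(3-methylbut-2-en-1-yl)benzene, via aryllithium 4 (not isolated)
Conditions: n-BuLi, THF, −78 → −20 °C; CuI (10 mol %), then 3, −78 °C → rt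
Reagents that add atoms: none
Why: Directed ortho-metalation removes the hydrogen flanked by both OMOM groups (the C–Cl bond, meta to that carbon, is inert to n-BuLi at this temperature), and copper-catalysed allylic substitution at the unhindered end of prenyl bromide should give the linear prenyl arene.

Step 3
Reactants: 5 1-chloro-2,4-bis(methoxymethoxy)-3-(3-methylbut-2-en-1-yl)benzene; 6 tert-butyl acetate
Product: 8 tert-butyl 2-[2,4-bis(methoxymethoxy)-3-(3-methylbut-2-en-1-yl)phenyl]acetate, via lithium ester enolate 7 (not isolated)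
Conditions: LiN(SiMe3)2 (3 equiv), Pd2(dba)3 (1 mol %), t-BuXPhos (2-di-tert-butylphosphino-2',4',6'-triisopropylbiphenyl, 4 mol %), toluene, rt → 50 °C
Reagents that add atoms: none
Why: Palladium-catalysed α-arylation of an ester enolate (Buchwald–Hartwig type), in which a bulky dialkylbiarylphosphine allows oxidative addition of electron-rich aryl chlorides near room temperature and favours monoarylation of tert-butyl acetate.

Step 4
Reactants: 8 tert-butyl 2-[2,4-bis(methoxymethoxy)-3-(3-methylbut-2-en-1-yl)phenyl]acetate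
Product: 9 methyl 2-[2,4-dihydroxy-3-(3-methylbut-2-en-1-yl)phenyl]acetate
Conditions: HCl (3 M in MeOH), 45 °C
Reagents that add atoms: methanol, CO
Why: Acid-catalysed acetal exchange removes both MOM groups and methanolic HCl exchanges the tert-butyl ester for the methyl ester (alkyl–oxygen cleavage, then Fischer esterification), conditions under which ortho-prenylphenols are commonly unmasked without closing to chromans.

Step 5
Reactants: 9 methyl 2-[2,4-dihydroxy-3-(3-methylbut-2-en-1-yl)phenyl]acetate
Product: 10 2-[2,4-dihydroxy-3-(3-methylbut-2-en-1-yl)phenyl]acetic acid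
Conditions: LiOH·H2O, THF/H2O (degassed), rt; then 1 M aq. HCl to pH 2, 0 °C
Reagents that add atoms: lithium hydroxide, [Li+].[OH-]
Why: Saponification of an unhindered methyl ester, run under argon because the resorcinol dianion is air-sensitive.

Step 6
Reactants: 10 2-[2,4-dihydroxy-3-(3-methylbut-2-en-1-yl)phenyl]acetic acid
Product: 11 6-hydroxy-7-(3-methylbut-2-en-1-yl)benzofuran-2(3H)-one
Conditions: EDC·HCl (N-(3-dimethylaminopropyl)-N'-ethylcarbodiimide hydrochloride), CH2Cl2 (dilute), 0 °C → rt
Reagents that add atoms: none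
Why: Carbodiimide-mediated lactonization closes the five-membered aryl ester (bond O1–C2) without acid, so the prenyl group is not exposed to chroman-forming conditions, and only the ortho hydroxyl can reach the activated carboxyl.

Step 7
Reactants: 11 6-hydroxy-7-(3-methylbut-2-en-1-yl)benzofuran-2(3H)-one
Product: 12 7-(3-methylbut-2-en-1-yl)-6-[(triisopropylsilyl)oxy]benzofuran-2(3H)-one
Conditions: TIPSCl, imidazole, DMF, rt
Reagents that add atoms: chlorotriisopropylsilane (TIPSCl), CC(C)[Si](Cl)(C(C)C)C(C)C
Why: Silylation of the only free phenol gives a hindered aryl silyl ether that masks O6 against O-formylation in step 8 and should resist the basic methanol of step 10.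

Step 8
Reactants: 12 7-(3-methylbut-2-en-1-yl)-6-[(triisopropylsilyl)oxy]benzofuran-2(3H)-one
Product: 14 2-chloro-7-(3-methylbut-2-en-1-yl)-6-[(triisopropylsilyl)oxy]benzofuran-3-carbaldehyde, via iminium chloride 13 (not isolated)
Conditions: POCl3, DMF, ClCH2CH2Cl, 0 → 60 °C; then aq. NaOAc, 0 °C → rt
Reagents that add atoms: N,N-dimethylformamide, CN(C)C=O; phosphoryl chloride, O=P(Cl)(Cl)Cl; water, O
Why: Vilsmeier–Haack–Arnold chloroformylation, in which the enolisable C3 methylene is formylated and the lactone oxygen of the resulting vinylogous carbamate is exchanged for chloride with aromatisation to the benzofuran, as is known for the parent benzofuran-2(3H)-one.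

Step 9
Reactants: 14 2-chloro-7-(3-methylbut-2-en-1-yl)-6-[(triisopropylsilyl)oxy]benzofuran-3-carbaldehyde; 15 ethynyltrimethylsilane
Product: 16 7-(3-methylbut-2-en-1-yl)-6-[(triisopropylsilyl)oxy]-2-[(trimethylsilyl)ethynyl]benzofuran-3-carbaldehyde
Conditions: PdCl2(PPh3)2 (5 mol %), CuI (10 mol %), Et3N, THF, 50 °C
Reagents that add atoms: none
Why: Sonogashira coupling, in which the C2–Cl bond behaves as a vinylogous acid chloride activated toward oxidative addition by the 3-formyl group.

Step 10
Reactants: 16 7-(3-methylbut-2-en-1-yl)-6-[(triisopropylsilyl)oxy]-2-[(trimethylsilyl)ethynyl]benzofuran-3-carbaldehyde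
Product: 17 2-ethynyl-7-(3-methylbut-2-en-1-yl)-6-[(triisopropylsilyl)oxy]benzofuran-3-carbaldehyde
Conditions: K2CO3 (0.2 equiv), MeOH/THF, 0 °C, short reaction time
Reagents that add atoms: none
Why: Methoxide-catalysed protodesilylation of the alkynylsilane, whose C(sp)–Si bond should cleave far faster than the hindered aryl triisopropylsilyl ether.

Step 11
Reactants: 18 methyl acetoacetate; 3 prenyl bromide
Product: 20 methyl 7-methyl-3-oxooct-6-enoate, via acetoacetate dianion 19 (not isolated)
Conditions: NaH, THF, 0 °C; n-BuLi, 0 °C; then 3, 0 °C → rt; aq. NH4Cl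
Reagents that add atoms: none
Why: Weiler dianion alkylation, in which the more reactive γ-carbanion of the β-keto ester dianion is alkylated by the primary allylic bromide.

Step 12
Reactants: 20 methyl 7-methyl-3-oxooct-6-enoate
Product: 21 methyl 7-methyl-3-[(trimethylsilyl)oxy]octa-2,6-dienoate
Conditions: Me3SiCl, Et3N, toluene, rt
Reagents that add atoms: chlorotrimethylsilane, C[Si](C)(C)Cl
Why: O-silylation of the enolised β-keto ester gives the silyl enol ether; its C2=C3 geometry is lost in the next step and does not matter.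

Step 13
Reactants: 21 methyl 7-methyl-3-[(trimethylsilyl)oxy]octa-2,6-dienoate
Product: 23 (3Z)-1-methoxy-7-methyl-1,3-bis[(trimethylsilyl)oxy]octa-1,3,6-triene, via lithium dienolate 22 (not isolated)
Conditions: LDA (commercial solution), THF, −78 °C; Me3SiCl, −78 °C → rt; hexane, filtration under argon, used crude
Reagents that add atoms: chlorotrimethylsilane, C[Si](C)(C)Cl
Why: γ-Deprotonation of the silyl enol ether ester and O-silylation of the dienolate at the ester oxygen give the Chan-type 1,3-bis(silyloxy)diene, as is established for 4-alkyl analogues.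

Step 14
Reactants: 17 2-ethynyl-7-(3-methylbut-2-en-1-yl)-6-[(triisopropylsilyl)oxy]benzofuran-3-carbaldehyde; 23 (3Z)-1-methoxy-7-methyl-1,3-bis[(trimethylsilyl)oxy]octa-1,3,6-triene
Product: 26 eryvarin Q 6-O-triisopropylsilyl ether, via cyclohexadiene adduct 24 (not isolated), via bis(trimethylsilyl) ether 25 (not isolated)
Conditions: 23 (4 equiv, two portions), BHT (cat.), toluene (1 M), 60 → 100 °C, sealed tube; then 1 M aq. HCl, THF, 0 °C
Reagents that add atoms: none
Why: Proposed new method: the HOMO of the trioxygenated diene is largest at C4 (the prenyl-bearing terminus) and the LUMO of the alkyne, conjugated through C2=C3 with the 3-formyl group, is largest at the terminal carbon, so an asynchronous concerted (4+2) cycloaddition should join diene C4 to the terminal alkyne carbon (C5'–C6') and the ketene acetal carbon to the internal alkyne carbon (C1'–C2'); the closest known reaction type is the Diels–Alder benzannulation of 1-alkoxy-1,3-bis(silyloxy)dienes with acetylenic esters and ketones, which has not been shown for an ethynylheteroarene activated only through a vinylogous formyl group. Ring B, the only ring closed, forms by this intermolecular (4+2) cycloaddition as cyclohexa-1,4-diene 24. The mixed methyl silyl ketal carbon of 24 should then lose methanol together with the hydrogen at C5', which aromatises the ring to 25, and dilute acid cleaves both trimethylsilyl ethers to the 2',4'-diol. The two sp3 centres of 24 are erased on aromatisation, so no stereocentre needs control. Two selectivities are needed: regiochemistry, secured by matching the nucleophilic diene terminus with the electrophilic alkyne carbon remote from the benzofuran, and preference for the alkyne over the formyl carbon, which is a vinylogous formate deactivated by O1 and is not activated because no Lewis acid is present.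

Step 15
Reactants: 26 eryvarin Q 6-O-triisopropylsilyl ether
Product: 27 eryvarin Q
Conditions: Bu4NF, AcOH (1:1), THF, 0 °C
Reagents that add atoms: none
Why: Fluoride-mediated cleavage of the aryl silyl ether, buffered with acetic acid so that the aldehyde and the two ortho-prenylphenols see neither strong base nor strong acid.

**Compound list**

1 | 4-chlororesorcinol (4-chlorobenzene-1,3-diol) | Oc1ccc(Cl)c(O)c1 | starting material
2 | 1-chloro-2,4-bis(methoxymethoxy)benzene | COCOc1ccc(Cl)c(OCOC)c1 | intermediate
3 | prenyl bromide (1-bromo-3-methylbut-2-ene) | CC(C)=CCBr | starting material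
4 | [3-chloro-2,6-bis(methoxymethoxy)phenyl]lithium | [Li]c1c(OCOC)ccc(Cl)c1OCOC | intermediate
5 | 1-chloro-2,4-bis(methoxymethoxy)-3-(3-methylbut-2-en-1-yl)benzene | COCOc1ccc(Cl)c(OCOC)c1CC=C(C)C | intermediate
6 | tert-butyl acetate | CC(=O)OC(C)(C)C | starting material
7 | lithium enolate of tert-butyl acetate | C=C(O[Li])OC(C)(C)C | intermediate
8 | tert-butyl 2-[2,4-bis(methoxymethoxy)-3-(3-methylbut-2-en-1-yl)phenyl]acetate | COCOc1ccc(CC(=O)OC(C)(C)C)c(OCOC)c1CC=C(C)C | intermediate
9 | methyl 2-[2,4-dihydroxy-3-(3-methylbut-2-en-1-yl)phenyl]acetate | COC(=O)Cc1ccc(O)c(CC=C(C)C)c1O | intermediate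
10 | 2-[2,4-dihydroxy-3-(3-methylbut-2-en-1-yl)phenyl]acetic acid | OC(=O)Cc1ccc(O)c(CC=C(C)C)c1O | intermediate
11 | 6-hydroxy-7-(3-methylbut-2-en-1-yl)benzofuran-2(3H)-one | O=C1Cc2ccc(O)c(CC=C(C)C)c2O1 | intermediate
12 | 7-(3-methylbut-2-en-1-yl)-6-[(triisopropylsilyl)oxy]benzofuran-2(3H)-one | O=C1Cc2ccc(O[Si](C(C)C)(C(C)C)C(C)C)c(CC=C(C)C)c2O1 | intermediate
13 | N-({2-chloro-7-(3-methylbut-2-en-1-yl)-6-[(triisopropylsilyl)oxy]benzofuran-3-yl}methylidene)-N-methylmethanaminium chloride | C[N+](C)=Cc1c(Cl)oc2c(CC=C(C)C)c(O[Si](C(C)C)(C(C)C)C(C)C)ccc12.[Cl-] | intermediate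
14 | 2-chloro-7-(3-methylbut-2-en-1-yl)-6-[(triisopropylsilyl)oxy]benzofuran-3-carbaldehyde | O=Cc1c(Cl)oc2c(CC=C(C)C)c(O[Si](C(C)C)(C(C)C)C(C)C)ccc12 | intermediate
15 | ethynyltrimethylsilane | C#C[Si](C)(C)C | starting material
16 | 7-(3-methylbut-2-en-1-yl)-6-[(triisopropylsilyl)oxy]-2-[(trimethylsilyl)ethynyl]benzofuran-3-carbaldehyde | O=Cc1c(C#C[Si](C)(C)C)oc2c(CC=C(C)C)c(O[Si](C(C)C)(C(C)C)C(C)C)ccc12 | intermediate
17 | 2-ethynyl-7-(3-methylbut-2-en-1-yl)-6-[(triisopropylsilyl)oxy]benzofuran-3-carbaldehyde | C#Cc1oc2c(CC=C(C)C)c(O[Si](C(C)C)(C(C)C)C(C)C)ccc2c1C=O | intermediate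
18 | methyl acetoacetate | COC(=O)CC(C)=O | starting material
19 | sodium lithium dianion of methyl acetoacetate | [CH2-]C([O-])=CC(=O)OC.[Na+].[Li+] | intermediate
20 | methyl 7-methyl-3-oxooct-6-enoate | COC(=O)CC(=O)CCC=C(C)C | intermediate
21 | methyl 7-methyl-3-[(trimethylsilyl)oxy]octa-2,6-dienoate (C2=C3 geometry not controlled) | COC(=O)C=C(CCC=C(C)C)O[Si](C)(C)C | intermediate
22 | lithium (3Z)-1-methoxy-7-methyl-3-[(trimethylsilyl)oxy]octa-1,3,6-trien-1-olate | CC(C)=CC/C=C(\O[Si](C)(C)C)C=C(OC)O[Li] | intermediate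
23 | (3Z)-1-methoxy-7-methyl-1,3-bis[(trimethylsilyl)oxy]octa-1,3,6-triene | CC(C)=CC/C=C(\O[Si](C)(C)C)C=C(OC)O[Si](C)(C)C | intermediate
24 | 2-[6-methoxy-3-(3-methylbut-2-en-1-yl)-4,6-bis(trimethylsilyloxy)cyclohexa-1,4-dien-1-yl]-7-(3-methylbut-2-en-1-yl)-6-[(triisopropylsilyl)oxy]benzofuran-3-carbaldehyde (mixture of diastereomers) | COC1(O[Si](C)(C)C)C=C(O[Si](C)(C)C)C(CC=C(C)C)C=C1c1oc2c(CC=C(C)C)c(O[Si](C(C)C)(C(C)C)C(C)C)ccc2c1C=O | intermediate
25 | 2-[5-(3-methylbut-2-en-1-yl)-2,4-bis(trimethylsilyloxy)phenyl]-7-(3-methylbut-2-en-1-yl)-6-[(triisopropylsilyl)oxy]benzofuran-3-carbaldehyde | CC(C)=CCc1cc(-c2oc3c(CC=C(C)C)c(O[Si](C(C)C)(C(C)C)C(C)C)ccc3c2C=O)c(O[Si](C)(C)C)cc1O[Si](C)(C)C | intermediate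
26 | eryvarin Q 6-O-triisopropylsilyl ether, 2-[2,4-dihydroxy-5-(3-methylbut-2-en-1-yl)phenyl]-7-(3-methylbut-2-en-1-yl)-6-[(triisopropylsilyl)oxy]benzofuran-3-carbaldehyde | CC(C)=CCc1cc(-c2oc3c(CC=C(C)C)c(O[Si](C(C)C)(C(C)C)C(C)C)ccc3c2C=O)c(O)cc1O | intermediate
27 | eryvarin Q, 2-[2,4-dihydroxy-5-(3-methylbut-2-en-1-yl)phenyl]-6-hydroxy-7-(3-methylbut-2-en-1-yl)benzofuran-3-carbaldehyde | CC(C)=CCc1cc(-c2oc3c(CC=C(C)C)c(O)ccc3c2C=O)c(O)cc1O | target

**Step count**

Total: 15 steps. Longest linear sequence: 12 steps (steps 1–10, then 14 and 15); the diene branch is 3 steps (11–13).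

**Steps most likely to fail**

1. Step 14 (proposed new method). The cycloaddition may be slower than thermal decay of the diene (silyl migration, desilylation), or the diene terminus may add to the formyl carbon instead of the alkyne. The adduct could also lose trimethylsilanol instead of methanol and leave a 2'-methyl ether. The fallback uses known chemistry, sets out from chloro aldehyde 14 and returns at 26: ring B is brought in intact by Suzuki–Miyaura coupling. Commercial 4,6-dibromoresorcinol is protected (MOMCl, i-Pr2NEt) to 1,5-dibromo-2,4-bis(methoxymethoxy)benzene F1. One bromine–lithium exchange (n-BuLi, THF, −78 °C) and CuI-catalysed reaction with prenyl bromide 3 give 1-bromo-2,4-bis(methoxymethoxy)-5-(3-methylbut-2-en-1-yl)benzene F2. A second exchange and quench with 2-isopropoxy-4,4,5,5-tetramethyl-1,3,2-dioxaborolane give 2-[2,4-bis(methoxymethoxy)-5-(3-methylbut-2-en-1-yl)phenyl]-4,4,5,5-tetramethyl-1,3,2-dioxaborolane F3. Coupling of F3 with 14 (Pd(PPh3)4, K2CO3, dioxane/H2O, 80 °C) gives 2-[2,4-bis(methoxymethoxy)-5-(3-methylbut-2-en-1-yl)phenyl]-7-(3-methylbut-2-en-1-yl)-6-[(triisopropylsilyl)oxy]benzofuran-3-carbaldehyde F4. Methanolic HCl at room temperature then removes the two MOM groups, the aryl silyl ether staying on, and the route is rejoined at 26.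

2. Step 8. Hydrogen chloride released in the warm Vilsmeier mixture may add to or cyclise the prenyl side chain, or loosen the silyl ether, before chloroformylation is complete. The fallback sets out from lactone 12 and returns at 14 by splitting the two events. Condensation with N,N-dimethylformamide dimethyl acetal (toluene, 60 °C) gives, under neutral conditions, 3-[(dimethylamino)methylidene]-7-(3-methylbut-2-en-1-yl)-6-[(triisopropylsilyl)oxy]benzofuran-2(3H)-one F5. Oxalyl chloride (CH2Cl2, 0 °C) then converts the vinylogous carbamate carbonyl of F5 into the chloro iminium chloride 13 with loss of carbon monoxide and carbon dioxide and without forming protic acid. Aqueous sodium acetate hydrolyses 13 to 14.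

3. Step 3. Oxidative addition into the hindered, electron-rich C–Cl bond may be too slow at the low temperature that the lithium ester enolate tolerates, so that Claisen self-condensation of tert-butyl acetate or double arylation takes over. The fallback sets out from aryl chloride 5 and returns at 9, using a nucleophile that tolerates heating and arylates only once. Palladium-catalysed arylation of dimethyl malonate (Pd(OAc)2, P(t-Bu)3·HBF4, K3PO4, toluene, 100 °C) gives dimethyl 2-[2,4-bis(methoxymethoxy)-3-(3-methylbut-2-en-1-yl)phenyl]malonate F6. Krapcho demethoxycarbonylation (LiCl, wet DMSO, 140 °C) gives methyl 2-[2,4-bis(methoxymethoxy)-3-(3-methylbut-2-en-1-yl)phenyl]acetate F7. The methanolic HCl of step 4 removes the MOM groups from F7 and delivers 9.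

**Further compounds**

F1 | step 14 | 1,5-dibromo-2,4-bis(methoxymethoxy)benzene | COCOc1cc(OCOC)c(Br)cc1Br
F2 | step 14 | 1-bromo-2,4-bis(methoxymethoxy)-5-(3-methylbut-2-en-1-yl)benzene | COCOc1cc(OCOC)c(CC=C(C)C)cc1Br
F3 | step 14 | 2-[2,4-bis(methoxymethoxy)-5-(3-methylbut-2-en-1-yl)phenyl]-4,4,5,5-tetramethyl-1,3,2-dioxaborolane | COCOc1cc(OCOC)c(CC=C(C)C)cc1B1OC(C)(C)C(C)(C)O1
F4 | step 14 | 2-[2,4-bis(methoxymethoxy)-5-(3-methylbut-2-en-1-yl)phenyl]-7-(3-methylbut-2-en-1-yl)-6-[(triisopropylsilyl)oxy]benzofuran-3-carbaldehyde | COCOc1cc(OCOC)c(CC=C(C)C)cc1-c1oc2c(CC=C(C)C)c(O[Si](C(C)C)(C(C)C)C(C)C)ccc2c1C=O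
F5 | step 8 | 3-[(dimethylamino)methylidene]-7-(3-methylbut-2-en-1-yl)-6-[(triisopropylsilyl)oxy]benzofuran-2(3H)-one | CN(C)C=C1C(=O)Oc2c(CC=C(C)C)c(O[Si](C(C)C)(C(C)C)C(C)C)ccc21
F6 | step 3 | dimethyl 2-[2,4-bis(methoxymethoxy)-3-(3-methylbut-2-en-1-yl)phenyl]malonate | COCOc1ccc(C(C(=O)OC)C(=O)OC)c(OCOC)c1CC=C(C)C
F7 | step 3 | methyl 2-[2,4-bis(methoxymethoxy)-3-(3-methylbut-2-en-1-yl)phenyl]acetate | COCOc1ccc(CC(=O)OC)c(OCOC)c1CC=C(C)C
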